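All runs are calculated for an exercise.

The vessel is closed, stirred and held at one temperature, and in it starting material and partner give product under free catalyst.

| flask | starting material | partner | free catalyst | time |
|---|---|---|---|---|
| south-east | 0.600 M | 0.660 M | 0.0120 M |  |
| north | 0.240 M | 0.300 M | 0.0120 M |  |
| north-east | 0.600 M | 0.660 M | 0.0180 M |  |
| north-west | 0.200 M | 0.660 M | 0.0120 M | 160 h |

- south-east run (time / h: [product] / M): 20: 0.095; 40: 0.164; 60: 0.227; 80: 0.265; 100: 0.294; 120: 0.316; 140: 0.334; 160: 0.338
- north run (time / h: [product] / M): 20: 0.039; 40: 0.060; 60: 0.080; 80: 0.090; 100: 0.097; 120: 0.091; 140: 0.098; 160: 0.097
- north-east run (time / h: [product] / M): 20: 0.136; 40: 0.239; 60: 0.304; 80: 0.347; 100: 0.370; 120: 0.392; 140: 0.405; 160: 0.414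

(readings scatter by 0.003 M)

- Overall: starting material + partner -> product, with free catalyst as catalyst.
- Constant volume, constant temperature.
- What is held in complexes is read along with the free species.
- "The second partner" is partner.
- An order is taken over about fifteen percent of the charge, up and down.

* apparent order in [free catalyst] of the starting rate, round the charge of the south-east run (the rate where two percent of its starting material have turned into product)
* product in the north-west run at 160 h, as a share of the starting material charged

The north run flattens near 0.097 M, short of its charge of 0.240 M of starting material. I carry one quantity, the reach G: the integral of dP/(SR) up to the product P where a flask stops, with S and R the concentrations of starting material and partner. For charges a and b of these two, G = ln[a(b−P)/(b(a−P))]/(b−a). The last reading of the north run gives 2.12 /M, my estimate of the reach at 0.0120 M of free catalyst, and it carries the scatter of that one reading.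

The north-west run has that same catalyst charge, and its limiting reagent, starting material, caps the share at 100%. The south-east run, also at 0.0120 M, is still rising from 0.316 M to 0.338 M, and its last reading gives 1.85 /M, so I take that as the lower bound: 65.8% in the north-west run. The north reading raised by twice the scatter gives 2.33 /M, hence 73.4% from above. My own figure, from 2.12 /M, is 70.3%.

The forecast, holding that "the catalyst dies", gives 68% and an order of 0.97. Its share lies inside my bracket, a little below my figure.

The flask gives 72.1% and an order of 1.0, inside the bracket too.

    free catalyst + starting material ⇌ catalyst-substrate complex, settled at all times (29.50 /M)
    catalyst-substrate complex + partner ⇌ ternary complex, settled at all times (0.3270 /M)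
    ternary complex → product + free catalyst (2.743 /h)
    free catalyst → spent catalyst (0.1357 /h)

Product and loss both run in proportion to free catalyst, so G grows with the catalyst charge; the north-west run has reached 2.24 /M at 160 h. It stands short of its charge at 160 h through the loss of free catalyst to spent catalyst: the same run without that loss gives >99.9%, a result that would overturn the forecast. Scaled by catalyst, the estimate from the north run gives the north-east run 3.18 /M and an estimated stopping product of 0.419 M, and its reading at 160 h is 0.414 M.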